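The temperature is the same in every run, so I read the differences between the curves against their charges and ask what the rate depends on.

| flask | starting material | partner | time |
|---|---|---|---|
| dawn | 0.600 M | 0.900 M |  |
| spring | 0.300 M | 0.900 M |  |
| midnight | 0.600 M | 2.70 M |  |
| winter | 0.0920 M | 0.900 M | 3.4 min |

- dawn run (time / min: [target] / M): 0.14: 0.031; 0.26: 0.069; 0.49: 0.099; 0.94: 0.184; 1.8: 0.282; 3.4: 0.392
- spring run (time / min: [target] / M): 0.14: 0.023; 0.26: 0.046; 0.49: 0.059; 0.94: 0.120; 1.8: 0.188; 3.4: 0.254
- midnight run (time / min: [target] / M): 0.14: 0.213; 0.26: 0.344; 0.49: 0.483; 0.94: 0.590; 1.8: 0.599; 3.4: 0.609

(each reading ± 0.006 M)

1. how the opening rate goes with [starting material] round the charge of the dawn run: the exponent of the rate at two percent of starting material gone to target (one fixed amount of target, the same in the runs compared)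
2. how the opening rate goes with [partner] round the charge of the dawn run: the exponent of the rate at two percent of starting material gone to target
3. target in the winter run at 3.4 min, as a share of the starting material charged
4. which of these the readings show (the product speeds the reaction / the second partner is lost in pairs / the substrate pairs with itself / nothing beyond the main steps)

- Overall: starting material + partner -> target.
- Constant volume, constant temperature.
- A reading of a species includes what of it is bound.
- "The second partner" is partner.
- An order is taken over about fifteen percent of the charge, up and down.

My first doubt is that the rate may depend on the target already made, so I set two moments of similar starting material but different target side by side. Late in the dawn run, between 1.8 min and 3.4 min, the rate is 0.0688 M min⁻¹, with partner near 0.563 M. At the opening of the spring run, up to 0.26 min, it is 0.177 M min⁻¹, with partner near 0.877 M. Starting material is about 0.263 M at the dawn moment and 0.277 M at the spring moment. Scaling the spring rate by the squared partner ratio gives 0.0729 M min⁻¹, so I see no effect of target and no extra loss of partner. The first readings of the midnight and dawn runs put the partner order at 1.75, a noisy figure, and I keep the square for scaling.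

Next comes starting material. The first 4 readings, summed, give spring over dawn a ratio ρ = 0.648, an order of 0.626 across the doubling, not 1. Of the options asked, pairing gives such an order. Let m be free starting material in a fast pre-equilibrium with its pair, so that the charge is m + 2Km², with the rate proportional to m. Then ρ gives m = 0.212 M in the dawn run and K = 4.31 M⁻¹. The dawn run has 35.4 % as its free share, the fraction of a charge that is unpaired. The local order at the dawn charge is (1 + 2Km)/(1 + 4Km) = 0.607. But ρ is a time average and K hangs steeply on it, so K remains a rough reading.

The winter charge has m = 0.0605 M at its start, a free share of 65.7 %. The opening dawn rate per free m, scaled to partner at its winter end value, gives k = 1.01 min⁻¹. Integrating gives ln(start m/m) + 4K(start m − m) = kt. The free starting material left at 3.4 min is small, so I drop its term, which is 0.0955 against kt = 3.43, and I commit to 93.9 %.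

The forecast says 0.4, 1.8, 93 % and nothing beyond the main steps, on the ground that “The curve looks like simple saturation”.

The simulation gives orders of 0.59 and 1.8, reports that the substrate pairs with itself, and puts 97.2 % of the winter charge in target, by these steps:

    starting material + partner → target (0.4194 M⁻¹ min⁻¹)
    starting material + 2 partner → target + partner (1.410 M⁻² min⁻¹)
    2 starting material ⇌ idle substrate dimer, settled at all times (7.630 M⁻¹)

In the dawn run the order in starting material is 0.59, and the same run without the joining into idle substrate dimer has 1.0. That joining is what my free share of 35.4 % reads in the dawn run. My free share at the start of the winter run is larger than that, at 65.7 %, and the winter run puts 97.2 % of its charge in target at 3.4 min.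

(The numbers in the tables are simulated for an exercise, and the scatter is random.)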